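## Structural features

Lespeflorin C6 is the α-hydroxydihydrochalcone (2S)-1-[2,4-dihydroxy-3,5-bis(3-methylbut-2-en-1-yl)phenyl]-2-hydroxy-3-(4-hydroxyphenyl)propan-1-one. A three-carbon chain C1(=O)–C2H(OH)–C3H2 joins a pentasubstituted resorcinol ring A (through C1′) to a 4-hydroxyphenyl ring B (through C3). Ring A carries, in order, the acyl group (C1′), OH (C2′, hydrogen-bonded to the ketone), prenyl (C3′), OH (C4′), prenyl (C5′) and its only hydrogen (C6′). The single stereocenter is C2 (S; OH > C1 > C3 > H). It has no stereogenic neighbour, but it lies α to an aryl ketone and can be lost by enolization under base or by α-ketol rearrangement. The fragile groups are the two trisubstituted olefins, each ortho to a free phenol (chroman formation under acid, reduction under hydrogenation or hydrogenolysis, attack by electrophilic halogen or peracid), the electron-rich phenols and the α-ketol. The real difficulty is ring A: prenyl groups must stand at C3′ (between two oxygens) and at C5′, next to an acyl group at C1′, and electrophilic substitution of a resorcinol does not deliver this selectively (C3′ versus C5′ versus O). The key step exploits the strict alternation O, prenyl, O, prenyl on C2′–C3′–C4′–C5′, which is the pattern of the bis-enol ether of a 2,4-diprenylated acetoacetate, while C1′–C6′ carry only the acyl chain and a hydrogen, the pattern of a terminal ynone. C2, C3 and ring B together are the skeleton of (S)-4-hydroxyphenyllactic acid, so the stereocenter can be bought.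

## Logic of the disconnections

14 to 13. The two O–Si bonds at the C2 oxygen and at the ring B oxygen are cut. The free hydroxyls would protonate the diene of the key step, and silyl ethers can be removed at the end without base (which would epimerize C2), without strong acid (which would cyclize prenyl onto phenol) and without hydrogen (which would reduce the olefins). There is no gain in skeleton. The demand on the forward step is a non-basic, weakly acidic fluoride cleavage.

13 to 6 and 11 (through 12). The ring A bonds C1′–C2′ and C5′–C6′ are cut, with formal return of methanol and two silyl groups. In one sentence: ring A is not substituted but made, by a Diels–Alder/aromatization of 6 with 11. The pentasubstituted benzene falls into two acyclic pieces of similar size, and all five substituents are placed by the regiochemistry of one cycloaddition, so no aromatic substitution is ever needed. The forward step demands one orientation of addition (C4 of 6 to the β-carbon of 11), the (3Z) geometry in 6, aromatization by loss of methanol and not of silanol, and neutral conditions that leave C2 alone.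

11 to 9 and 10. The bond between C1 and the alkyne carbon that becomes C1′ is cut. An N-methoxy-N-methyl amide stops cleanly at the ketone stage, and the two-carbon piece is commercial. The forward step must avoid conjugate addition of the released amine to the ynone and must not enolize C2.

9 to 8 to 7. The two O–Si bonds and the amide C–N bond are cut. 7 already contains C2 with the (S) configuration, C3 and ring B, so the stereocenter is taken from the chiral pool and never created. The forward steps demand N-acylation in the presence of two free hydroxyls and no racemization, which an α-hydroxy acid, lacking an oxazolone pathway, allows.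

6 to 5 to 4. The two enol O–Si bonds are cut one after the other, which reveals a β-ketoester. The forward steps demand O-silylation and not C-silylation, and γ-deprotonation that places the C4 substituent on the outside of the diene.

4 to 3 and 2, then 3 to 1 and 2. The two C–C bonds to the prenyl CH2 groups are cut. Because they are made on an sp3 acetoacetate (γ through the dianion, α through the monoanion), the question of where ring A is prenylated is settled by enolate chemistry with full positional fidelity. The forward steps demand the order γ first, α second, and monoalkylation each time.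

## Other disconnections considered

Alternative 1: the route that comes to mind first cuts the C2–C3 bond at the chalcone oxidation level. A Claisen–Schmidt condensation of the protected diprenyl acetophenone A1 with a protected 4-hydroxybenzaldehyde would give chalcone A2. Asymmetric epoxidation (Juliá–Colonna type) would give epoxy ketone A3, and reductive opening of the benzylic C3–O bond would give the ketol. The chosen plan is preferred on three grounds.
- A1 has to be made first, and its two prenyl groups must go onto a resorcinol by electrophilic substitution or repeated metalation, so the regiochemical problem is only moved.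
- The stereocenter is created late by reagent control. Electron-transfer reductions of α,β-epoxy ketones cleave the C2–O bond and give the β-hydroxy ketone, while the catalytic hydrogenolysis that cleaves C3–O endangers both trisubstituted olefins.
- The sequence is linear and longer.

Alternative 2: a Danheiser benzannulation cuts C1′–C2′, C2′–C3′ and C4′–C5′. Siloxyalkyne A4 and cyclobutenone A5 would give, through a vinylketene, the resorcinol monosilyl ether A6 with both prenyl groups and both oxygens in place. The mechanism itself argues against it: a vinylketene that also carried the acyl group would need a 4-acylcyclobutenone or a 2-diazo-1,3-diketone precursor, neither a dependable vinylketene source. C1′ therefore emerges as CH, and the C1′–C1 bond still needs a separate ortho-acylation of the acid-sensitive arene A6. A4 and A5 each need several steps, and only four of the five substituents are set by the ring construction.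

Alternative 3: the aryl–carbonyl bond C1′–C1 is cut in its intramolecular form, an anionic Fries rearrangement. Bromine–lithium exchange on aryl ester A7, made from the acid derived from 7, would trigger a 1,3 O-to-C acyl shift to ketone A8. The stereocenter is again bought, but the bromo-diprenyl-resorcinol part of A7 still requires regiocontrolled double prenylation and a bromination in the presence of two electron-rich olefins. The aryllithium is also generated next to an ester with an acidic C2–H, so enolization and butyl addition compete with the acyl shift. The chosen plan avoids all aromatic substitution and metalation.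

Key step: step 8

Assumption: 7, the retentive diazotization product of L-tyrosine, is taken as a purchasable chiral-pool acid, and 10 is used as its commercial THF solution. TBS stands for tert-butyldimethylsilyl.

## Steps

Step 1
Reactants: 1 methyl acetoacetate; 2 prenyl bromide (1-bromo-3-methylbut-2-ene)
Product: 3 methyl 7-methyl-3-oxooct-6-enoate
Conditions: NaH, THF, 0 °C; n-BuLi, 0 °C; then 2, 0 → 25 °C; aq. HCl work-up
Reagents that add atoms: none
Why: Dianion (γ) alkylation of a β-ketoester: the second deprotonation creates the more reactive terminal carbanion, which alkylates the primary allylic bromide by SN2 at C4 only. No stereocenter is formed.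

Step 2
Reactants: 3 methyl 7-methyl-3-oxooct-6-enoate; 2 prenyl bromide
Product: 4 methyl 7-methyl-2-(3-methylbut-2-en-1-yl)-3-oxooct-6-enoate (racemic)
Conditions: NaH, THF, 0 °C; then 2 (1 equiv), 0 → 25 °C
Reagents that add atoms: none
Why: The sodium enolate of the β-ketoester is C-alkylated at the doubly activated C2 by the soft allylic bromide. The new C2 stereocenter is racemic and is erased in steps 3 and 8.

Step 3
Reactants: 4 methyl 7-methyl-2-(3-methylbut-2-en-1-yl)-3-oxooct-6-enoate
Product: 5 methyl 7-methyl-2-(3-methylbut-2-en-1-yl)-3-(trimethylsilyloxy)octa-2,6-dienoate (mixture of C2=C3 isomers)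
Conditions: Me3SiCl, Et3N, hexane, 25 °C; filtration under argon
Reagents that add atoms: chlorotrimethylsilane, C[Si](C)(C)Cl
Why: O-Silylation of the enolizable β-ketoester gives the β-silyloxy enoate. Its double-bond geometry does not matter, because C2=C3 becomes the central single bond of the diene.

Step 4
Reactants: 5 methyl 7-methyl-2-(3-methylbut-2-en-1-yl)-3-(trimethylsilyloxy)octa-2,6-dienoate
Product: 6 (3Z)-1-methoxy-7-methyl-2-(3-methylbut-2-en-1-yl)-1,3-bis(trimethylsilyloxy)octa-1,3,6-triene
Conditions: LiN(i-Pr)2, THF, −78 °C; Me3SiCl, −78 → 25 °C; non-aqueous work-up, used crude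
Reagents that add atoms: chlorotrimethylsilane, C[Si](C)(C)Cl
Why: Kinetic γ-deprotonation of the vinylogous ester gives the extended dienolate, which is silylated on the ester oxygen to the 1-methoxy-1,3-bis(silyloxy)diene. Allylic 1,3-strain with the fully substituted C2 in the planar dienolate should place the C4 alkyl group cis to the C3 oxygen, that is (3Z), the geometry in which it points outward in the s-cis diene.

Step 5
Reactants: 7 (2S)-2-hydroxy-3-(4-hydroxyphenyl)propanoic acid
Product: 8 (2S)-2-hydroxy-3-(4-hydroxyphenyl)-N-methoxy-N-methylpropanamide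
Conditions: MeNHOMe·HCl, EDC·HCl, HOBt, N-methylmorpholine, DMF/CH2Cl2, 0 → 25 °C
Reagents that add atoms: N,O-dimethylhydroxylamine hydrochloride, CNOC.Cl
Why: Carbodiimide/HOBt amidation: the amine is far more nucleophilic than the phenol or the secondary alcohol. An α-hydroxy acid has no oxazolone pathway, so C2 keeps the (S) configuration of the chiral pool.

Step 6
Reactants: 8 (2S)-2-hydroxy-3-(4-hydroxyphenyl)-N-methoxy-N-methylpropanamide
Product: 9 (2S)-2-(tert-butyldimethylsilyloxy)-3-[4-(tert-butyldimethylsilyloxy)phenyl]-N-methoxy-N-methylpropanamide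
Conditions: TBSCl, imidazole, DMF, 25 °C
Reagents that add atoms: tert-butyldimethylsilyl chloride, CC(C)(C)[Si](C)(C)Cl
Why: Standard imidazole-promoted silylation of a phenol and a secondary alcohol. C2 is not touched.

Step 7
Reactants: 9 (2S)-2-(tert-butyldimethylsilyloxy)-3-[4-(tert-butyldimethylsilyloxy)phenyl]-N-methoxy-N-methylpropanamide; 10 ethynylmagnesium bromide
Product: 11 (4S)-4-(tert-butyldimethylsilyloxy)-5-[4-(tert-butyldimethylsilyloxy)phenyl]pent-1-yn-3-one
Conditions: HC≡CMgBr, THF, −10 → 0 °C; inverse quench into cold aq. NaHSO4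
Reagents that add atoms: none
Why: Weinreb ketone synthesis: the magnesium chelate of the tetrahedral adduct resists a second addition and shields the α-position from enolization. The acidic inverse quench protonates the released N,O-dimethylhydroxylamine before it can add to the ynone.

Step 8
Reactants: 6 (3Z)-1-methoxy-7-methyl-2-(3-methylbut-2-en-1-yl)-1,3-bis(trimethylsilyloxy)octa-1,3,6-triene; 11 (4S)-4-(tert-butyldimethylsilyloxy)-5-[4-(tert-butyldimethylsilyloxy)phenyl]pent-1-yn-3-one
Product: 13 (2S)-2-(tert-butyldimethylsilyloxy)-3-[4-(tert-butyldimethylsilyloxy)phenyl]-1-[2,4-dihydroxy-3,5-bis(3-methylbut-2-en-1-yl)phenyl]propan-1-one, via cyclohexa-1,4-diene cycloadduct 12 (not isolated)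
Conditions: 6 (1.5 equiv), toluene, 25 → 70 °C, argon; then 1 M aq. HCl, THF, 0 °C
Reagents that add atoms: none
Why: This is a normal-electron-demand Diels–Alder reaction of a 1-alkoxy-1,3-bis(silyloxy)buta-1,3-diene with an acetylenic ketone followed by aromatization, a known way to make resorcinol derivatives. The cycloaddition is strongly asynchronous: the largest HOMO coefficient of 6 lies at C4, the CH terminus remote from the ketene acetal, and bonds first to the unsubstituted β-carbon of 11, after which C1 of 6 closes onto the α-carbon to give 12. Ring A is thus closed by an intermolecular [4+2] cycloaddition that forms C5′–C6′ and C1′–C2′. On acidic work-up the ketal carbon of 12 should lose methanol, because the alkyl ether oxygen is more basic than the silyl ether oxygen; the two O–SiMe3 bonds are hydrolysed and loss of the hydrogen at C5′ aromatizes the ring, leaving free hydroxyls at C2′ and C4′. Regioselectivity is the one selectivity needed, and it is secured by the three oxygen donors of 6 pushing towards C4 and by the ynone acceptor, which together place the acyl group ortho to the C2′ oxygen and para to the C4′ oxygen, and by the fact that the leading bond joins the two least hindered termini. The (3Z) geometry of 6 keeps the prenyl CH2 outside in the s-cis conformer, and the trisubstituted prenyl olefins are inert as dienophiles or enophiles at this temperature. No permanent stereocenter is created: the two sp3 ring carbons of 12 are erased on aromatization, and C2, which is neither deprotonated in the neutral and then briefly acidic medium nor involved in bonding, is carried through as (S). The TBS ethers survive brief cold dilute acid, while the trimethylsilyl groups do not.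

Step 9
Reactants: 13 (2S)-2-(tert-butyldimethylsilyloxy)-3-[4-(tert-butyldimethylsilyloxy)phenyl]-1-[2,4-dihydroxy-3,5-bis(3-methylbut-2-en-1-yl)phenyl]propan-1-one
Product: 14 lespeflorin C6, (2S)-1-[2,4-dihydroxy-3,5-bis(3-methylbut-2-en-1-yl)phenyl]-2-hydroxy-3-(4-hydroxyphenyl)propan-1-one
Conditions: HF·pyridine, pyridine, THF, 0 → 25 °C
Reagents that add atoms: none
Why: Fluoride-mediated cleavage of the aryl and the secondary alkyl silyl ether under buffered, weakly acidic conditions. There is no base to enolize the C2 ketol, and the acid is too weak to protonate the prenyl olefins towards chroman formation.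

## Compound list

1 | methyl acetoacetate | CC(=O)CC(=O)OC | starting material
2 | prenyl bromide (1-bromo-3-methylbut-2-ene) | CC(C)=CCBr | starting material
3 | methyl 7-methyl-3-oxooct-6-enoate | COC(=O)CC(=O)CCC=C(C)C | intermediate
4 | methyl 7-methyl-2-(3-methylbut-2-en-1-yl)-3-oxooct-6-enoate (racemic) | COC(=O)C(CC=C(C)C)C(=O)CCC=C(C)C | intermediate
5 | methyl 7-methyl-2-(3-methylbut-2-en-1-yl)-3-(trimethylsilyloxy)octa-2,6-dienoate (C2=C3 isomer mixture) | COC(=O)C(CC=C(C)C)=C(O[Si](C)(C)C)CCC=C(C)C | intermediate
6 | (3Z)-1-methoxy-7-methyl-2-(3-methylbut-2-en-1-yl)-1,3-bis(trimethylsilyloxy)octa-1,3,6-triene | COC(O[Si](C)(C)C)=C(CC=C(C)C)/C(O[Si](C)(C)C)=C/CC=C(C)C | intermediate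
7 | (2S)-2-hydroxy-3-(4-hydroxyphenyl)propanoic acid | O=C(O)[C@@H](O)Cc1ccc(O)cc1 | starting material
8 | (2S)-2-hydroxy-3-(4-hydroxyphenyl)-N-methoxy-N-methylpropanamide | CON(C)C(=O)[C@@H](O)Cc1ccc(O)cc1 | intermediate
9 | (2S)-2-(tert-butyldimethylsilyloxy)-3-[4-(tert-butyldimethylsilyloxy)phenyl]-N-methoxy-N-methylpropanamide | CON(C)C(=O)[C@@H](O[Si](C)(C)C(C)(C)C)Cc1ccc(O[Si](C)(C)C(C)(C)C)cc1 | intermediate
10 | ethynylmagnesium bromide | C#C[Mg]Br | starting material
11 | (4S)-4-(tert-butyldimethylsilyloxy)-5-[4-(tert-butyldimethylsilyloxy)phenyl]pent-1-yn-3-one | C#CC(=O)[C@@H](O[Si](C)(C)C(C)(C)C)Cc1ccc(O[Si](C)(C)C(C)(C)C)cc1 | intermediate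
12 | (2S)-2-(tert-butyldimethylsilyloxy)-3-[4-(tert-butyldimethylsilyloxy)phenyl]-1-[6-methoxy-3,5-bis(3-methylbut-2-en-1-yl)-4,6-bis(trimethylsilyloxy)cyclohexa-1,4-dien-1-yl]propan-1-one (ring C3/C6 epimer mixture) | COC1(O[Si](C)(C)C)C(CC=C(C)C)=C(O[Si](C)(C)C)C(CC=C(C)C)C=C1C(=O)[C@@H](O[Si](C)(C)C(C)(C)C)Cc1ccc(O[Si](C)(C)C(C)(C)C)cc1 | intermediate
13 | (2S)-2-(tert-butyldimethylsilyloxy)-3-[4-(tert-butyldimethylsilyloxy)phenyl]-1-[2,4-dihydroxy-3,5-bis(3-methylbut-2-en-1-yl)phenyl]propan-1-one | CC(C)=CCc1cc(C(=O)[C@@H](O[Si](C)(C)C(C)(C)C)Cc2ccc(O[Si](C)(C)C(C)(C)C)cc2)c(O)c(CC=C(C)C)c1O | intermediate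
14 | lespeflorin C6, (2S)-1-[2,4-dihydroxy-3,5-bis(3-methylbut-2-en-1-yl)phenyl]-2-hydroxy-3-(4-hydroxyphenyl)propan-1-one | CC(C)=CCc1cc(C(=O)[C@@H](O)Cc2ccc(O)cc2)c(O)c(CC=C(C)C)c1O | target

## Step count and least certain steps

Total step count: 9. Longest linear sequence: 6 steps (steps 1, 2, 3, 4, 8, 9). The ynone branch (steps 5, 6, 7) joins at step 8.

Step 8 (key step). Three things may go wrong.
- The cycloaddition may be interrupted after the first C–C bond by silyl transfer (an open-chain Mukaiyama–Michael outcome), because closure at the fully substituted ketene-acetal terminus is sterically slow.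
- Aromatization may proceed by loss of silanol in place of methanol, leaving the C2′ oxygen methylated.
- Any (3E) diene would not take part, since its C4 substituent points inward.

Fallback by known chemistry, setting out from 9 and returning at 14: the C1′–C1 bond is made by directed ortho-metalation instead. Resorcinol is converted with MOMCl and i-Pr2NEt into 1,3-bis(methoxymethoxy)benzene F1. Lithiation between the two acetal oxygens (n-BuLi, THF, 0 °C), transmetalation with CuBr·SMe2 and alkylation with 2 should give 1,3-bis(methoxymethoxy)-2-(3-methylbut-2-en-1-yl)benzene F2. A second ortho-lithiation and prenylation (n-BuLi, TMEDA; CuBr·SMe2; 2) should give 1,3-bis(methoxymethoxy)-2,4-bis(3-methylbut-2-en-1-yl)benzene F3. A third lithiation at the only remaining position ortho to an acetal oxygen, followed by addition to 9, should give (2S)-1-[2,4-bis(methoxymethoxy)-3,5-bis(3-methylbut-2-en-1-yl)phenyl]-2-(tert-butyldimethylsilyloxy)-3-[4-(tert-butyldimethylsilyloxy)phenyl]propan-1-one F4. HCl in MeOH at 0–25 °C then removes all four protecting groups to give 14.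

Step 4. C-silylation may compete with O-silylation, geometric control at C3=C4 may be incomplete, and the very moisture-sensitive diene may hydrolyse on handling. All three come from the tetrasubstituted, doubly branched dienolate.

Fallback, setting out from 1 and returning at 13: the substituent that creates the geometric problem is taken off the diene and installed after the benzannulation. Alkylation of 1 with 2 (K2CO3, acetone) gives methyl 2-(3-methylbut-2-en-1-yl)-3-oxobutanoate F5. Double soft enolization (Me3SiOTf, Et3N, Et2O, 0 °C) gives 1-methoxy-2-(3-methylbut-2-en-1-yl)-1,3-bis(trimethylsilyloxy)buta-1,3-diene F6, which has an unsubstituted terminus and therefore no C3=C4 geometry. Cycloaddition with 11 and the same acidic work-up should give (2S)-2-(tert-butyldimethylsilyloxy)-3-[4-(tert-butyldimethylsilyloxy)phenyl]-1-[2,4-dihydroxy-3-(3-methylbut-2-en-1-yl)phenyl]propan-1-one F7. Tsuji–Trost O-alkylation of the non-chelated C4′ hydroxyl (Pd(PPh3)4, a zerovalent palladium catalyst, with tert-butyl 2-methylbut-3-en-2-yl carbonate, THF) gives the aryl 1,1-dimethylallyl ether (2S)-2-(tert-butyldimethylsilyloxy)-3-[4-(tert-butyldimethylsilyloxy)phenyl]-1-[2-hydroxy-4-(2-methylbut-3-en-2-yloxy)-3-(3-methylbut-2-en-1-yl)phenyl]propan-1-one F8. An aromatic Claisen rearrangement (toluene, 110 °C) to the only free ortho position, C5′, then gives 13.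

Step 7. The released N,O-dimethylhydroxylamine may add in conjugate fashion to the terminal ynone during the quench, and C2 may erode if the ynone meets base, because its α-hydrogen is activated by the ketone.

Fallback, setting out from 9 and returning at 11: reduction with i-Bu2AlH (THF, −78 °C) gives (2S)-2-(tert-butyldimethylsilyloxy)-3-[4-(tert-butyldimethylsilyloxy)phenyl]propanal F9. Addition of 10 gives (4S)-4-(tert-butyldimethylsilyloxy)-5-[4-(tert-butyldimethylsilyloxy)phenyl]pent-1-yn-3-ol F10 as a mixture of C3 epimers, which is of no consequence. Oxidation with Dess–Martin periodinane gives 11 with no amine present.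

Step 9. Cleavage of the hindered secondary silyl ether next to the ketone may be slow. Longer exposure invites acid-promoted cyclization of a prenyl group onto the neighbouring phenol or enolization at C2.

Fallback, setting out from 8 and returning at 14: more labile silyl groups are carried, so that the work-up of the benzannulation itself unveils the target. Et3SiCl and imidazole convert 8 into (2S)-N-methoxy-N-methyl-2-(triethylsilyloxy)-3-[4-(triethylsilyloxy)phenyl]propanamide F11. Addition of 10 gives (4S)-4-(triethylsilyloxy)-5-[4-(triethylsilyloxy)phenyl]pent-1-yn-3-one F12. Cycloaddition with 6 as in step 8, followed by dilute HCl in aqueous THF/MeOH at 0 °C, should cleave all four silyl ethers during aromatization and give 14 directly.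

## Further compounds

F1 | step 8 | 1,3-bis(methoxymethoxy)benzene | COCOc1cccc(OCOC)c1
F2 | step 8 | 1,3-bis(methoxymethoxy)-2-(3-methylbut-2-en-1-yl)benzene | COCOc1cccc(OCOC)c1CC=C(C)C
F3 | step 8 | 1,3-bis(methoxymethoxy)-2,4-bis(3-methylbut-2-en-1-yl)benzene | COCOc1ccc(CC=C(C)C)c(OCOC)c1CC=C(C)C
F4 | step 8 | (2S)-1-[2,4-bis(methoxymethoxy)-3,5-bis(3-methylbut-2-en-1-yl)phenyl]-2-(tert-butyldimethylsilyloxy)-3-[4-(tert-butyldimethylsilyloxy)phenyl]propan-1-one | CC(C)=CCc1cc(C(=O)[C@@H](O[Si](C)(C)C(C)(C)C)Cc2ccc(O[Si](C)(C)C(C)(C)C)cc2)c(OCOC)c(CC=C(C)C)c1OCOC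
F5 | step 4 | methyl 2-(3-methylbut-2-en-1-yl)-3-oxobutanoate | COC(=O)C(CC=C(C)C)C(C)=O
F6 | step 4 | 1-methoxy-2-(3-methylbut-2-en-1-yl)-1,3-bis(trimethylsilyloxy)buta-1,3-diene | COC(O[Si](C)(C)C)=C(CC=C(C)C)C(=C)O[Si](C)(C)C
F7 | step 4 | (2S)-2-(tert-butyldimethylsilyloxy)-3-[4-(tert-butyldimethylsilyloxy)phenyl]-1-[2,4-dihydroxy-3-(3-methylbut-2-en-1-yl)phenyl]propan-1-one | CC(C)=CCc1c(O)ccc(C(=O)[C@@H](O[Si](C)(C)C(C)(C)C)Cc2ccc(O[Si](C)(C)C(C)(C)C)cc2)c1O
F8 | step 4 | (2S)-2-(tert-butyldimethylsilyloxy)-3-[4-(tert-butyldimethylsilyloxy)phenyl]-1-[2-hydroxy-4-(2-methylbut-3-en-2-yloxy)-3-(3-methylbut-2-en-1-yl)phenyl]propan-1-one | C=CC(C)(C)Oc1ccc(C(=O)[C@@H](O[Si](C)(C)C(C)(C)C)Cc2ccc(O[Si](C)(C)C(C)(C)C)cc2)c(O)c1CC=C(C)C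
F9 | step 7 | (2S)-2-(tert-butyldimethylsilyloxy)-3-[4-(tert-butyldimethylsilyloxy)phenyl]propanal | O=C[C@@H](O[Si](C)(C)C(C)(C)C)Cc1ccc(O[Si](C)(C)C(C)(C)C)cc1
F10 | step 7 | (4S)-4-(tert-butyldimethylsilyloxy)-5-[4-(tert-butyldimethylsilyloxy)phenyl]pent-1-yn-3-ol (C3 epimer mixture) | C#CC(O)[C@@H](O[Si](C)(C)C(C)(C)C)Cc1ccc(O[Si](C)(C)C(C)(C)C)cc1
F11 | step 9 | (2S)-N-methoxy-N-methyl-2-(triethylsilyloxy)-3-[4-(triethylsilyloxy)phenyl]propanamide | CON(C)C(=O)[C@@H](O[Si](CC)(CC)CC)Cc1ccc(O[Si](CC)(CC)CC)cc1
F12 | step 9 | (4S)-4-(triethylsilyloxy)-5-[4-(triethylsilyloxy)phenyl]pent-1-yn-3-one | C#CC(=O)[C@@H](O[Si](CC)(CC)CC)Cc1ccc(O[Si](CC)(CC)CC)cc1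
A1 | alternative 1 | 1-[2,4-bis(methoxymethoxy)-3,5-bis(3-methylbut-2-en-1-yl)phenyl]ethan-1-one | CC(=O)c1cc(CC=C(C)C)c(OCOC)c(CC=C(C)C)c1OCOC
A2 | alternative 1 | (2E)-1-[2,4-bis(methoxymethoxy)-3,5-bis(3-methylbut-2-en-1-yl)phenyl]-3-[4-(methoxymethoxy)phenyl]prop-2-en-1-one | COCOc1ccc(/C=C/C(=O)c2cc(CC=C(C)C)c(OCOC)c(CC=C(C)C)c2OCOC)cc1
A3 | alternative 1 | [2,4-bis(methoxymethoxy)-3,5-bis(3-methylbut-2-en-1-yl)phenyl]{(2S,3R)-3-[4-(methoxymethoxy)phenyl]oxiran-2-yl}methanone | O=C(c1cc(CC=C(C)C)c(OCOC)c(CC=C(C)C)c1OCOC)[C@H]1O[C@@H]1c1ccc(OCOC)cc1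
A4 | alternative 2 | triisopropyl[(5-methylhex-4-en-1-yn-1-yl)oxy]silane | CC(C)=CCC#CO[Si](C(C)C)(C(C)C)C(C)C
A5 | alternative 2 | 2-(3-methylbut-2-en-1-yl)cyclobut-2-en-1-one | O=C1CC=C1CC=C(C)C
A6 | alternative 2 | 2,4-bis(3-methylbut-2-en-1-yl)-3-(triisopropylsilyloxy)phenol | CC(C)=CCc1ccc(O)c(CC=C(C)C)c1O[Si](C(C)C)(C(C)C)C(C)C
A7 | alternative 3 | 6-bromo-2,4-bis(3-methylbut-2-en-1-yl)-3-(triisopropylsilyloxy)phenyl (2S)-2-(tert-butyldimethylsilyloxy)-3-[4-(tert-butyldimethylsilyloxy)phenyl]propanoate | CC(C)=CCc1cc(Br)c(OC(=O)[C@@H](O[Si](C)(C)C(C)(C)C)Cc2ccc(O[Si](C)(C)C(C)(C)C)cc2)c(CC=C(C)C)c1O[Si](C(C)C)(C(C)C)C(C)C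
A8 | alternative 3 | (2S)-2-(tert-butyldimethylsilyloxy)-3-[4-(tert-butyldimethylsilyloxy)phenyl]-1-[2-hydroxy-3,5-bis(3-methylbut-2-en-1-yl)-4-(triisopropylsilyloxy)phenyl]propan-1-one | CC(C)=CCc1cc(C(=O)[C@@H](O[Si](C)(C)C(C)(C)C)Cc2ccc(O[Si](C)(C)C(C)(C)C)cc2)c(O)c(CC=C(C)C)c1O[Si](C(C)C)(C(C)C)C(C)C
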